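# Proposed total synthesis of rhamnazin 3-O-sulfate (18) through a propargyl aryl ether Claisen cascade

## The problem

Rhamnazin 3-O-sulfate (18) is a flavonol: a 4H-chromen-4-one (rings A and C) with a 4-hydroxy-3-methoxyphenyl ring B on C2, a sulfated enolic oxygen on C3, and a phloroglucinol-type ring A with OH on C5 and OMe on C7. It has no stereocentre; the stereocentres that appear on the way (C2 of a flavene, C2 to C4 of a diol) are erased when ring C becomes the aromatic pyranone, so none needs absolute control. The real tasks are to close ring C between a ring A and a ring B unit with C3 and C4 at the right oxidation level, and to bring five peripheral oxygens into four different states. The sulfate monoester is the fragile group: protic and Lewis acids cleave it, so it must enter late and be followed only by mild base or neutral operations. The 4'-OH is sulfated more readily than the 3-OH and therefore needs a mask that can be removed beside the sulfate. The 5-OH, held by a hydrogen bond to the C4 carbonyl, needs none, and the same peri relationship lets a 5-methyl ether be removed selectively beside the 7- and 3'-methyl ethers. The feature that opens the key step is the connectivity of ring C: O1 links C8a of ring A to the benzylic C2, and C4 is bonded to C4a, the carbon ortho to that oxygen. This is what an aryl 1-arylpropargyl ether leaves behind after a Claisen shift and recyclisation, and because the ring A oxygens at C5 and C7 are both meta to O1, the phenol partner can be the symmetric 3,5-dimethoxyphenol (6).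

## Retrosynthesis

**18 from 17.** The last bond cut is the acyl–oxygen bond of a 4'-O-pivalate in the potassium sulfate 17. An ester is chosen over a benzyl or silyl ether because an aryl ester falls to methoxide, towards which a sulfate monoester anion is inert, and because the acyloxy group weakens ring B as a donor in the thermal step. The forward reaction must cleave a hindered ester at room temperature and then protonate the salt briefly in the cold.

**17 from 16.** The S–O bond at O3 is cut next, leading to the 3,5-diol 16. Sulfating here, and not earlier, keeps the sulfate away from the Lewis acid and the oxidants. Selectivity rests on the substrate: the 4'-oxygen is acylated and the chelated 5-OH resists sulfur trioxide–amine complexes, so only the 3-OH should react.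

**16 from 15.** The O–CH3 bond at C5 is cut, giving the 5,7-dimethyl ether 15. Carrying both ring A oxygens as methyl ethers is what makes the phenol partner symmetric; the price is one chelation-controlled demethylation, which needs the C4 carbonyl and therefore comes after the flavonol is formed.

**15 from 12 from 11.** The C4 carbonyl and the C3 hydroxyl are traced back, through the cis-diol 12, to the two C–O bonds added across the C3=C4 alkene of flavene 11. This alkene is the only reactive π bond of 11, so one dihydroxylation places both oxygens, and a double oxidation to the 3,4-dione level followed by tautomerisation gives the pyranone. The precursor 11 is simpler by two oxygens and carries no oxidation-level problem.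

**11 from 7 (key disconnection).** In 11 the C4–C4a bond is cut and O1–C2 is understood as re-formed, which leads to the aryl propargyl ether 7. Compared with a cut at O1–C2 alone (an oxa-Michael closure of a chalcone) this makes the carbon–carbon bond to ring A without any acylation of an electron-rich arene. The forward reaction is asked for one regioisomer and for the six-membered ring; the symmetry of the 3,5-dimethoxyphenyl group answers the first and a neutral medium the second.

**7 from 5 and 6.** The propargylic C–O bond is cut to give carbonate 5 and 3,5-dimethoxyphenol (6). A copper-catalysed propargylic substitution is preferred to a base-mediated SN2 reaction because the secondary, benzylic centre reacts through a copper allenylidene without elimination. The reaction must alkylate oxygen and not the nucleophilic ring carbons of 6.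

**5 from 4 from 2 and 3; 2 from 1.** The carbonate is traced to alcohol 4, and its C–C bond between the carbinol carbon and the alkyne is cut to aldehyde 2 and ethynylmagnesium bromide (3). Aldehyde 2 is vanillin (1) with the phenol pivaloylated. Ring B thus comes with its oxygen pattern from a commodity aldehyde.

## Roads not taken

**Alternative 1:** Ring A, not ring C, is cut: C8a–C8, C5–C6, C7–C8 and C4a–C5 would be formed in a Danheiser benzannulation. Irradiation of the pyranonyl diazoketone A2 would trigger a Wolff rearrangement to a vinylketene, which adds methoxyacetylene A3; cyclobutenone opening and 6π closure would give the flavone A1.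
- Merits: A1 arrives with the 5-OH free and the 7-OMe in place, both fixed by the mechanism, so there is no demethylation step. Its benzyl-type ethers allow an end game without acid or base. In both respects it is better than the chosen plan.
- Weak points: A2 must be built from kojic acid A4 by a long sequence (protection, arylation next to the ring oxygen, oxidation of the hydroxymethyl group, diazoketone formation). A3 is volatile and unstable. A 4-pyranone double bond has not been shown to serve as the vinyl unit of this benzannulation, and the pyranone chromophore is itself photolabile.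
- Comparison: the chosen plan reaches the bicycle 11 in five steps by reactions of known type, and sets one Lewis-acid step and two oxidations against the elegance of A1.

**Alternative 2:** O1–C2 and C3–C4 are cut. An amine base would promote oxa-Michael addition of salicylaldehyde A6 to nitrostyrene A7, followed by an intramolecular Henry reaction and dehydration, giving the 3-nitro-2H-chromene A5.
- Merits: the ring closure is convergent and runs at ambient temperature, milder than a thermal rearrangement. The 5-O-benzyl group of A6 is distinct from the 7-OMe from the start, so no peri-demethylation is needed and both benzyl ethers could fall in a final neutral hydrogenolysis; here this road is as good as or better than the chosen one.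
- Weak points: A6 requires three phloroglucinol oxygens to be told apart before the key step. In A5 carbon 3 carries nitrogen and C4 is a CH, so a Nef-type conversion to a flavan-3-one and a separate oxidation of C4 are needed, on sensitive intermediates and without a short, reliable precedent.
- Comparison: flavene 11 offers a bare C3=C4 alkene that takes both oxygens in one dihydroxylation, which makes the chosen route shorter after ring closure despite its hotter key step.

**Alternative 3:** O1–C8a and C4–C4a are cut in an aryne annulation. Fluoride would release a 3,5-dimethoxy-substituted aryne from the silyl triflate A9; the enolate oxygen of keto ester A10 would add at the aryne carbon meta to methoxy and the resulting aryl anion would attack the ester, giving the flavone A8.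
- Merits: this is the most convergent road and lands directly at the flavonol oxidation level with the 3-oxygen in place, saving the dihydroxylation and oxidation of the chosen plan. That is a real advantage of two steps.
- Weak points: β-keto ester enolates normally attack arynes through carbon and insert the aryne into the C–C bond, so the O-arylation and acyl transfer sequence would be a new method at the central step. Fluoride and enolate threaten the aryl pivalate, A9 needs several steps from 6, and the 5-O-demethylation remains.
- Comparison: the chosen plan accepts two extra redox steps in exchange for a ring-forming step of established type whose regiochemistry is fixed by symmetry, not by an O-versus-C preference that usually goes the other way.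

Key step: step 5

Remark on the chemistry: 18 is drawn as the hydrogen sulfate; such esters are normally kept as potassium salts, so the acid form is generated only in the last operation, in the cold, and the salt would be the stored form.

Remark on the chemistry: species that exist only until aqueous work-up (the magnesium alkoxide, boron chelates, and the pyridinium and dipotassium salts of the products) are treated as the unquenched form of the product and are not numbered.

## Route

Step 1
Reactants: 1 vanillin
Product: 2 4-formyl-2-methoxyphenyl pivalate
Conditions: PivCl, Et3N, DMAP (cat.), CH2Cl2, 0 °C → rt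
Reagents that add atoms: pivaloyl chloride, CC(C)(C)C(=O)Cl
Why: DMAP-catalysed acylation of the phenol; the pivalate should survive the Grignard addition at low temperature, the thermal step and BCl3, tempers ring B as a donor, and is removable last by methanolysis.

Step 2
Reactants: 2 4-formyl-2-methoxyphenyl pivalate; 3 ethynylmagnesium bromide
Product: 4 4-(1-hydroxyprop-2-yn-1-yl)-2-methoxyphenyl pivalate (racemic)
Conditions: THF, −78 → −40 °C; aq. NH4Cl work-up
Reagents that add atoms: none
Why: 1,2-addition of an alkynyl Grignard reagent; at −78 °C the aldehyde is far more electrophilic than the hindered aryl pivalate, and the carbinol centre is formed racemic, which suffices because this carbon ends as the sp2 C2 of the flavonol.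

Step 3
Reactants: 4 4-(1-hydroxyprop-2-yn-1-yl)-2-methoxyphenyl pivalate (racemic)
Product: 5 4-[1-(methoxycarbonyloxy)prop-2-yn-1-yl]-2-methoxyphenyl pivalate (racemic)
Conditions: ClCO2Me, pyridine, DMAP (cat.), CH2Cl2, 0 °C
Reagents that add atoms: methyl chloroformate, COC(=O)Cl
Why: carbonate formation from a secondary alcohol and a chloroformate; the methyl carbonate is the leaving group needed for copper allenylidene formation and releases its own base on ionisation.

Step 4
Reactants: 5 4-[1-(methoxycarbonyloxy)prop-2-yn-1-yl]-2-methoxyphenyl pivalate (racemic); 6 3,5-dimethoxyphenol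
Product: 7 4-[1-(3,5-dimethoxyphenoxy)prop-2-yn-1-yl]-2-methoxyphenyl pivalate (racemic)
Conditions: (CuOTf)2·C6H6 (5 mol %), 2,6-bis(4,4-dimethyl-2-oxazolin-2-yl)pyridine (10 mol %), iPr2NEt (1.5 equiv), MeCN, 0 °C → rt
Reagents that add atoms: none
Why: copper-catalysed propargylic etherification: the copper acetylide of 5 expels the carbonate to give an aryl-stabilised copper allenylidene, which the amine-bound phenol attacks at the γ-carbon through oxygen, not through its ring carbons; the product is racemic.

Step 5
Reactants: 7 4-[1-(3,5-dimethoxyphenoxy)prop-2-yn-1-yl]-2-methoxyphenyl pivalate (racemic)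
Product: 11 4-(5,7-dimethoxy-2H-chromen-2-yl)-2-methoxyphenyl pivalate (racemic), via allenyl dienone 8 (not isolated), via allenylphenol 9 (not isolated), via vinyl quinone methide 10 (not isolated)
Conditions: PhNEt2 (0.05 M, degassed), 185 °C, argon, sealed vessel
Reagents that add atoms: none
Why: This is the thermal aryl propargyl ether Claisen rearrangement to a 2H-chromene, long used for 2,2-dimethylchromenes and also known for aryl 1-arylpropargyl ethers. A [3,3]-sigmatropic shift joins the alkyne terminus to the ortho carbon (C4–C4a) and gives allenyl dienone 8, which enolises to allenylphenol 9. A 1,5-hydrogen shift from the phenolic oxygen to the central allene carbon gives the Z-configured vinyl ortho-quinone methide 10. Thermal oxa-6π electrocyclisation (disrotatory, six-membered ring, O1–C2) then closes the pyran ring of 11. C2 is the only stereocentre; it passes through a planar carbon in 10 and is re-formed racemic, which is all the route needs because it later becomes sp2. Regioselectivity is secured because the two ortho carbons of the 3,5-dimethoxyphenyl ether are equivalent and the para carbon cannot take part in the [3,3] shift. The chromene should win over five-membered closure to a benzofuran because in a neutral, fluoride-free medium the hydrogen shift of 9 outruns phenoxide addition to the allene, and the pivalate tempers ring B so that heterolysis of the benzylic propargylic C–O bond should not compete.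

Step 6
Reactants: 11 4-(5,7-dimethoxy-2H-chromen-2-yl)-2-methoxyphenyl pivalate (racemic)
Product: 12 4-[(2R*,3S*,4S*)-3,4-dihydroxy-5,7-dimethoxy-3,4-dihydro-2H-chromen-2-yl]-2-methoxyphenyl pivalate (racemic, 2,3-trans-3,4-cis)
Conditions: OsO4 (2 mol %), NMO (1.5 equiv), acetone–H2O (8:1), 0 °C → rt; aq. Na2SO3 quench, neutral work-up
Reagents that add atoms: N-methylmorpholine N-oxide, C[N+]1([O-])CCOCC1; water, O
Why: Upjohn dihydroxylation; syn addition of OsO4 to the electron-rich C3=C4 bond on the face anti to the C2 aryl group should give the racemic 2,3-trans-3,4-cis diol (relative configuration set by the C2 substituent and of no later consequence); the acid-labile benzylic 4-OH is the reason for the neutral work-up.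

Step 7
Reactants: 12 4-[(2R*,3S*,4S*)-3,4-dihydroxy-5,7-dimethoxy-3,4-dihydro-2H-chromen-2-yl]-2-methoxyphenyl pivalate (racemic)
Product: 15 4-(3-hydroxy-5,7-dimethoxy-4-oxo-4H-chromen-2-yl)-2-methoxyphenyl pivalate, via dihydroflavonol 13 (not isolated), via flavan-3,4-dione 14 (not isolated)
Conditions: 2-iodoxybenzoic acid (IBX, 3 equiv), DMSO, rt → 40 °C
Reagents that add atoms: none
Why: IBX oxidation of a vicinal diol to the 1,2-dicarbonyl level without C–C cleavage: the benzylic 4-OH is expected to go first (13), then the α-ketol to dione 14, whose C2–H (benzylic, α-oxy, α-keto) tautomerises spontaneously to the aromatic 3-hydroxy-4-pyranone, a diosphenol; all three stereocentres are erased.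

Step 8
Reactants: 15 4-(3-hydroxy-5,7-dimethoxy-4-oxo-4H-chromen-2-yl)-2-methoxyphenyl pivalate
Product: 16 4-(3,5-dihydroxy-7-methoxy-4-oxo-4H-chromen-2-yl)-2-methoxyphenyl pivalate
Conditions: BCl3 (1 M in CH2Cl2, 3 equiv), CH2Cl2, −78 → 0 °C; then ice-water, rt, 1 h
Reagents that add atoms: none
Why: chelation-controlled peri-demethylation: boron bridges the C4 carbonyl and the 5-methoxy oxygen in a six-membered chelate and chloride removes that methyl group only; the 7- and 3'-methoxy groups lack a chelating neighbour and the pivalate should be inert at or below 0 °C.

Step 9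
Reactants: 16 4-(3,5-dihydroxy-7-methoxy-4-oxo-4H-chromen-2-yl)-2-methoxyphenyl pivalate
Product: 17 potassium 5-hydroxy-7-methoxy-2-[3-methoxy-4-(pivaloyloxy)phenyl]-4-oxo-4H-chromen-3-yl sulfate
Conditions: SO3·pyridine (3 equiv), pyridine, rt → 45 °C; then aq. KHCO3, 0 °C; reversed-phase (C18) chromatography
Reagents that add atoms: sulfur trioxide pyridine complex, O=S(=O)([O-])[n+]1ccccc1; potassium hydrogencarbonate, [K+].OC([O-])=O
Why: O-sulfation with a sulfur trioxide–amine complex; the 4'-oxygen is masked and the 5-OH, tied to the carbonyl by a strong six-membered hydrogen bond, resists such reagents, so only the 3-OH should react; isolation as the potassium salt keeps the acid-labile ester ionised.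

Step 10
Reactants: 17 potassium 5-hydroxy-7-methoxy-2-[3-methoxy-4-(pivaloyloxy)phenyl]-4-oxo-4H-chromen-3-yl sulfate
Product: 18 rhamnazin 3-O-sulfate, 5-hydroxy-2-(4-hydroxy-3-methoxyphenyl)-7-methoxy-4-oxo-4H-chromen-3-yl hydrogen sulfate
Conditions: K2CO3 (2 equiv), MeOH, rt; then 0.5 M aq. HCl to pH 2, 0 °C; C18 solid-phase extraction (H2O, then MeCN–H2O), freeze-drying
Reagents that add atoms: none
Why: base-mediated transesterification (methanolysis) of an aryl ester: phenoxide is a good leaving group, so even the pivalate should be cleaved at room temperature, while the sulfate monoester anion repels methoxide and is cleaved only by acid; short cold acidification and desalting then deliver the hydrogen sulfate.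

## Compound list

1 | vanillin (4-hydroxy-3-methoxybenzaldehyde) | COc1cc(C=O)ccc1O | starting material
2 | 4-formyl-2-methoxyphenyl pivalate | COc1cc(C=O)ccc1OC(=O)C(C)(C)C | intermediate
3 | ethynylmagnesium bromide | C#C[Mg]Br | starting material
4 | 4-(1-hydroxyprop-2-yn-1-yl)-2-methoxyphenyl pivalate (racemic) | C#CC(O)c1ccc(OC(=O)C(C)(C)C)c(OC)c1 | intermediate
5 | 4-[1-(methoxycarbonyloxy)prop-2-yn-1-yl]-2-methoxyphenyl pivalate (racemic) | COC(=O)OC(C#C)c1ccc(OC(=O)C(C)(C)C)c(OC)c1 | intermediate
6 | 3,5-dimethoxyphenol | COc1cc(O)cc(OC)c1 | starting material
7 | 4-[1-(3,5-dimethoxyphenoxy)prop-2-yn-1-yl]-2-methoxyphenyl pivalate (racemic) | C#CC(Oc1cc(OC)cc(OC)c1)c1ccc(OC(=O)C(C)(C)C)c(OC)c1 | intermediate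
8 | 4-[3-(2,4-dimethoxy-6-oxocyclohexa-2,4-dien-1-yl)propa-1,2-dien-1-yl]-2-methoxyphenyl pivalate (mixture of stereoisomers) | O=C1C=C(OC)C=C(OC)C1C=C=Cc1ccc(OC(=O)C(C)(C)C)c(OC)c1 | intermediate (not isolated)
9 | 4-[3-(2-hydroxy-4,6-dimethoxyphenyl)propa-1,2-dien-1-yl]-2-methoxyphenyl pivalate (racemic allene) | Oc1cc(OC)cc(OC)c1C=C=Cc1ccc(OC(=O)C(C)(C)C)c(OC)c1 | intermediate (not isolated)
10 | 4-[3-(2,4-dimethoxy-6-oxocyclohexa-2,4-dien-1-ylidene)prop-1-en-1-yl]-2-methoxyphenyl pivalate (Z at the exocyclic double bond) | O=C1C=C(OC)C=C(OC)/C1=C/C=Cc1ccc(OC(=O)C(C)(C)C)c(OC)c1 | intermediate (not isolated)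
11 | 4-(5,7-dimethoxy-2H-chromen-2-yl)-2-methoxyphenyl pivalate (racemic) | COc1cc(OC)c2C=CC(c3ccc(OC(=O)C(C)(C)C)c(OC)c3)Oc2c1 | intermediate
12 | 4-[(2R*,3S*,4S*)-3,4-dihydroxy-5,7-dimethoxy-3,4-dihydro-2H-chromen-2-yl]-2-methoxyphenyl pivalate (racemic, one enantiomer drawn) | COc1cc(OC)c2c(c1)O[C@H](c1ccc(OC(=O)C(C)(C)C)c(OC)c1)[C@@H](O)[C@H]2O | intermediate
13 | 4-[(2R*,3R*)-3-hydroxy-5,7-dimethoxy-4-oxo-3,4-dihydro-2H-chromen-2-yl]-2-methoxyphenyl pivalate (racemic trans, one enantiomer drawn) | COc1cc(OC)c2c(c1)O[C@H](c1ccc(OC(=O)C(C)(C)C)c(OC)c1)[C@@H](O)C2=O | intermediate (not isolated)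
14 | 4-(5,7-dimethoxy-3,4-dioxo-3,4-dihydro-2H-chromen-2-yl)-2-methoxyphenyl pivalate (racemic) | COc1cc(OC)c2c(c1)OC(c1ccc(OC(=O)C(C)(C)C)c(OC)c1)C(=O)C2=O | intermediate (not isolated)
15 | 4-(3-hydroxy-5,7-dimethoxy-4-oxo-4H-chromen-2-yl)-2-methoxyphenyl pivalate | COc1cc(OC)c2c(=O)c(O)c(-c3ccc(OC(=O)C(C)(C)C)c(OC)c3)oc2c1 | intermediate
16 | 4-(3,5-dihydroxy-7-methoxy-4-oxo-4H-chromen-2-yl)-2-methoxyphenyl pivalate | COc1cc(O)c2c(=O)c(O)c(-c3ccc(OC(=O)C(C)(C)C)c(OC)c3)oc2c1 | intermediate
17 | potassium 5-hydroxy-7-methoxy-2-[3-methoxy-4-(pivaloyloxy)phenyl]-4-oxo-4H-chromen-3-yl sulfate | COc1cc(O)c2c(=O)c(OS(=O)(=O)[O-])c(-c3ccc(OC(=O)C(C)(C)C)c(OC)c3)oc2c1.[K+] | intermediate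
18 | rhamnazin 3-O-sulfate, 5-hydroxy-2-(4-hydroxy-3-methoxyphenyl)-7-methoxy-4-oxo-4H-chromen-3-yl hydrogen sulfate | COc1cc(O)c2c(=O)c(OS(=O)(=O)O)c(-c3ccc(O)c(OC)c3)oc2c1 | target

## Step count and risks

Total: 10 steps. Longest linear sequence: 10 steps, from vanillin (1) to 18; the Grignard reagent 3 and the phenol 6 are commercial and enter at steps 2 and 4.

Least certain steps:

**Step 5 (key step).** At 185 °C the doubly activated benzylic–propargylic C–O bond may ionise before the sigmatropic shift, leading to recombination at ring carbon or to oligomers, and the flavene may disproportionate or oxidise in air during isolation. The fallback avoids the propargyl ether altogether and enters the same cascade one stage later. It sets out from aldehyde 2 and phenol 6 and comes back at 11. Wittig olefination of 2 with (triphenylphosphoranylidene)acetaldehyde should give 4-[(E)-3-oxoprop-1-en-1-yl]-2-methoxyphenyl pivalate F1. F1 and 6, heated with PhB(OH)2 and a little propionic acid in toluene with removal of water, should condense ortho-specifically to 4-[(E)-2-(5,7-dimethoxy-2-phenyl-4H-1,3,2-benzodioxaborin-4-yl)ethenyl]-2-methoxyphenyl pivalate F2. F2 fragments at about 110 °C to the same quinone methide 10, which closes to 11.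

**Step 7.** The free diol may undergo oxidative C–C cleavage, or its 4-OH may ionise before it is oxidised. The fallback separates the two oxidations and starts from 12, returning at 15. Activated MnO2 in CH2Cl2 should oxidise only the benzylic 4-OH and give 13 as an isolated compound. Dess–Martin periodinane buffered with NaHCO3 should then take the α-ketol to 14, which tautomerises to 15. This fallback makes no compound outside the list (F0).

**Step 4.** The copper allenylidene may be attacked by the ring carbons of the phloroglucinol-type phenol (Friedel–Crafts propargylation) in place of its oxygen. The fallback sets out from alcohol 4, omits 5, and returns at 7: a Mitsunobu etherification of 4 with 6 (PPh3, DIAD, THF, 0 °C), in which the phenoxide oxygen displaces the alkoxyphosphonium group. No compound outside the list is made (F0).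

**Step 8.** Boron may be sequestered in a five-membered chelate between O3 and the carbonyl, so that demethylation stalls and forcing conditions cost the pivalate or the 3'-methyl group. The fallback masks the 3-OH first; it sets out from 15 and returns at 16. Acetylation (Ac2O, pyridine) should give 5,7-dimethoxy-2-[3-methoxy-4-(pivaloyloxy)phenyl]-4-oxo-4H-chromen-3-yl acetate F3, in which only the O4/O5 chelate is possible. BCl3 demethylation of F3 should give 5-hydroxy-7-methoxy-2-[3-methoxy-4-(pivaloyloxy)phenyl]-4-oxo-4H-chromen-3-yl acetate F4. Pyrrolidine (1 equiv, CH2Cl2, 0 °C) should then aminolyse the unhindered enol acetate of F4 much faster than the pivalate, giving 16.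

## Further compounds

F1 | step 5 | 4-[(E)-3-oxoprop-1-en-1-yl]-2-methoxyphenyl pivalate | O=C/C=C/c1ccc(OC(=O)C(C)(C)C)c(OC)c1
F2 | step 5 | 4-[(E)-2-(5,7-dimethoxy-2-phenyl-4H-1,3,2-benzodioxaborin-4-yl)ethenyl]-2-methoxyphenyl pivalate (racemic) | COc1cc(OC)c2C(/C=C/c3ccc(OC(=O)C(C)(C)C)c(OC)c3)OB(c3ccccc3)Oc2c1
F0 | step 7 | none | none
F0 | step 4 | none | none
F3 | step 8 | 5,7-dimethoxy-2-[3-methoxy-4-(pivaloyloxy)phenyl]-4-oxo-4H-chromen-3-yl acetate | COc1cc(OC)c2c(=O)c(OC(C)=O)c(-c3ccc(OC(=O)C(C)(C)C)c(OC)c3)oc2c1
F4 | step 8 | 5-hydroxy-7-methoxy-2-[3-methoxy-4-(pivaloyloxy)phenyl]-4-oxo-4H-chromen-3-yl acetate | COc1cc(O)c2c(=O)c(OC(C)=O)c(-c3ccc(OC(=O)C(C)(C)C)c(OC)c3)oc2c1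
A1 | alternative 1 | 2-[4-(benzyloxy)-3-methoxyphenyl]-5-hydroxy-7-methoxy-3-[(4-methoxybenzyl)oxy]-4H-chromen-4-one | COc1cc(O)c2c(=O)c(OCc3ccc(OC)cc3)c(-c3ccc(OCc4ccccc4)c(OC)c3)oc2c1
A2 | alternative 1 | 2-[4-(benzyloxy)-3-methoxyphenyl]-6-(2-diazoacetyl)-3-[(4-methoxybenzyl)oxy]-4H-pyran-4-one | [N-]=[N+]=CC(=O)c1cc(=O)c(OCc2ccc(OC)cc2)c(-c2ccc(OCc3ccccc3)c(OC)c2)o1
A3 | alternative 1 | methoxyacetylene (methoxyethyne) | COC#C
A4 | alternative 1 | kojic acid, 5-hydroxy-2-(hydroxymethyl)-4H-pyran-4-one | OCc1cc(=O)c(O)co1
A5 | alternative 2 | 5-(benzyloxy)-2-[4-(benzyloxy)-3-methoxyphenyl]-7-methoxy-3-nitro-2H-chromene (racemic) | COc1cc(OCc2ccccc2)c2C=C([N+](=O)[O-])C(c3ccc(OCc4ccccc4)c(OC)c3)Oc2c1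
A6 | alternative 2 | 2-(benzyloxy)-6-hydroxy-4-methoxybenzaldehyde | COc1cc(O)c(C=O)c(OCc2ccccc2)c1
A7 | alternative 2 | 1-(benzyloxy)-2-methoxy-4-[(E)-2-nitroethenyl]benzene | COc1cc(/C=C/[N+](=O)[O-])ccc1OCc1ccccc1
A8 | alternative 3 | 5,7-dimethoxy-3-(methoxymethoxy)-2-[3-methoxy-4-(pivaloyloxy)phenyl]-4H-chromen-4-one | COCOc1c(-c2ccc(OC(=O)C(C)(C)C)c(OC)c2)oc2cc(OC)cc(OC)c2c1=O
A9 | alternative 3 | 3,5-dimethoxy-2-(trimethylsilyl)phenyl trifluoromethanesulfonate | COc1cc(OC)c([Si](C)(C)C)c(OS(=O)(=O)C(F)(F)F)c1
A10 | alternative 3 | methyl 2-(methoxymethoxy)-3-[3-methoxy-4-(pivaloyloxy)phenyl]-3-oxopropanoate | COCOC(C(=O)OC)C(=O)c1ccc(OC(=O)C(C)(C)C)c(OC)c1
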